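**Numbering used throughout**

1 5-hydroxyvanillin; 2 its dibenzyl ether; 3 dimethyl succinate; 4 Stobbe half-ester; 5 (R) acid; 6 S-ethyl thioester; 7 (R) aldehyde (precursor of the key step); 8 vanillyl alcohol; 9 vanillyl p-tolyl sulfone; 10 quinone methide of ring A; 11 (2R,3R) aldehyde (product of the key step); 12 hydroxy ester; 13 di-O-benzyl lactone; 14 (-)-thujaplicatin.

## Analysis of the target

(-)-Thujaplicatin (14) is a dibenzylbutyrolactone lignan. Its core is a γ-butyrolactone (O1, C2 carbonyl, C3, C4, C5); C4 carries the methylene C7 bound to ring A (4-hydroxy-3-methoxyphenyl), and C3 carries the methylene C7' bound to ring B (3,4-dihydroxy-5-methoxyphenyl). There are two adjacent stereocentres, C3 (R) and C4 (R), with the two benzyl groups trans, which is also the more stable arrangement on this ring. C3 lies alpha to the lactone carbonyl and can be epimerised; C4 has no activating neighbour in the lactone and must be correct when it is made. The sensitive groups are three free phenols, two of them a catechol on ring B that oxidises readily in air under base, and the lactone, which alkoxide or hydroxide opens. The difficulty is that two benzyl groups differing only in their oxygen pattern must be placed on neighbouring carbons with absolute control at C4. The strategy rests on ring A: its hydroxyl is para to C7, so the C7–ring A unit is the reduced form of a para-quinone methide with C7 as the methylene terminus. If C5 is held at the aldehyde level, C4 is its alpha-carbon and can serve as an enamine nucleophile, so the C4–C7 bond can form by conjugate addition with re-aromatisation of ring A, whose phenol stays free.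

## Retrosynthetic reasoning

14 to 13. The last operation is the release of the ring B catechol. Both of its oxygens are carried as benzyl ethers in 13, because these survive alkoxide, hydride, a secondary amine and mild acid and are removed together under neutral reductive conditions that leave the lactone and C3 alone. The ring A phenol is already free in 13.

13 to 12 to 11. The C5–O1 bond is cut. Opening the lactone gives hydroxy ester 12, and raising C5 to the aldehyde level gives 11. This is where the plan gains its leverage: as an aldehyde, C5 makes C4 nucleophilic. The forward sequence is a carbonyl reduction and an acid-catalysed ring closure. Base equilibration of C3 after ring closure is deliberately left out: it would correct a C3 error, but it would also turn the cis lactone that stems from a C4 error into the enantiomer of 13. A cis isomer is therefore removed as a diastereomer at the stage of 13.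

11 to 7 and 10. The C4–C7 bond is cut. Cutting C3–C7' instead would be the classical enolate alkylation, but it presupposes a lactone in which C4 is already set. Cutting C4–C7 lets the most distinctive feature of ring A do the work: the electrophile is quinone methide 10 and the nucleophile is the enamine of aldehyde 7. The forward reaction must form one C–C bond and one stereocentre (C4) under control of a chiral secondary amine, with C3 as a bystander.

10 to 9 to 8. Quinone methide 10 carries no stabilising substituents and cannot be stored. It is traced to sulfone 9, which releases 10 by loss of arylsulfinate when its phenol is deprotonated. Sulfone 9 comes in one step from vanillyl alcohol 8.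

7 to 6 to 5. The aldehyde carbon C5 is traced to a free carboxylic acid through thioester 6. This path distinguishes C5 from the ester carbon C2 without hydride reagents that would attack both, and it avoids a γ-hydroxy ester that could lactonise the wrong way.

5 to 4. The C3–H and C7'–H bonds are cut, which leads to alkylidene succinate half-ester 4. The free carboxyl group next to the alkene is the chelating handle that an asymmetric hydrogenation needs, so C3 is set by a catalyst and independently of C4.

4 to 2 and 3. The C3=C7' bond is cut. A Stobbe condensation of aldehyde 2 with dimethyl succinate 3 forms it and leaves one carboxyl as acid (the future C5) and the other as methyl ester (the future C2), which is the differentiation the later steps need.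

2 to 1. Aldehyde 2 is the dibenzyl ether of 5-hydroxyvanillin 1, which already has the ring B oxygen pattern.

## Alternatives that were turned down

Alternative 1: The C4–C5 bond is cut, and C5 is delivered from a silicon tether on an oxygen at C7.
- Forward key step: the (bromomethyl)dimethylsilyl ether A1 of an (R) benzylic allylic alcohol is treated with Bu3SnH and AIBN. The α-silyl radical closes a five-membered ring (5-exo) on C4, the β-carbon of the enoate, and the α-ester radical at C3 takes a hydrogen atom, giving oxasilolane A2. Tamao oxidation, lactonisation and hydrogenolysis of the benzylic C7–O bond with the benzyl ethers would follow.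
- For it: the cyclisation is a dependable radical reaction, the C7 centre relays to C4 through a compact cyclic transition state, and C5 arrives at the alcohol level the lactone needs.
- Against it: C7 of 14 is a plain methylene, so an oxygenated stereocentre must be built enantioselectively and then deleted. C3 is formed by hydrogen-atom transfer to an acyclic radical without control, so base equilibration after lactonisation is compulsory. Stoichiometric Bu3SnH is needed, and ring A must be masked, giving three benzyl ethers.
- Comparison: on the predictability of the bond-forming event this route is stronger, since the chosen route depends on the transient electrophile 10. The chosen route offers absolute control at C4 from a catalyst with no auxiliary stereocentre, a C3 centre that is already set, no tin, and two steps from the key-step product 11 to 14.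

Alternative 2: Both C–H bonds at C3 and C4 are cut, leading to the flat butenolide A3.
- Forward key step: CuH, generated from Cu(OAc)2, a chiral bisphosphine such as DTBM-SEGPHOS, polymethylhydrosiloxane and tert-butanol, adds hydride to C4, and the enolate is protonated at C3. This gives A4, the tribenzyl ether of 14 with the trans arrangement.
- For it: it is the shortest conceivable endgame. One catalytic step makes both centres on the finished skeleton, C3 settles to trans, only hydrogenolysis remains, and A3 needs no stereocontrol in its assembly.
- Against it: asymmetric CuH conjugate reductions are at their best with β-substituted unsaturated lactones whose alkene is trisubstituted. In A3 the alkene is tetrasubstituted, and C4 carries two sp3 substituents of similar size (the ring oxymethylene C5 and the benzyl carbon C7), so both rate and face discrimination are doubtful. A3 can also isomerise under basic conditions to the aryl-conjugated exocyclic alkene, which would be reduced with a different outcome.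
- Comparison: this route is stronger on step economy after the key step and on ease of handling. The chosen route places the stereodetermining event at a trisubstituted enamine carbon whose two faces differ as hydrogen against a branched chain, and it sets C3 in a separate, well-understood step.

Alternative 3: Two bonds are cut at once, C3–C4 and C7–ring A, leading to vinylboronic acid pinacol ester A5, alkenyl bromide A6 and aryl triflate A7.
- Forward key step: the ate complex from A5 and lithiated A6 (t-BuLi) reacts with A7 under Pd(OAc)2 and a chiral MandyPhos ligand. The alkenyl group shifts from boron to C4 while the aryl group bonds to C7, giving boronic ester A8.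
- For it: three components are joined, two C–C bonds and the C4 centre are made in one catalytic step, no phenol-specific reactivity is required, and boron is a versatile handle.
- Against it: A8 has boron where C5 belongs and a methylidene where the C2 carboxyl belongs. One-carbon homologation at boron, oxidation, hydroboration of a 1,1-disubstituted alkene (C3 formed without reliable control), oxidation to the acid level, lactonisation, equilibration and hydrogenolysis would follow, the longest sequence after the key step of all four plans. The C7' protons of A6 are both allylic and benzylic, so deprotonation can compete with bromine–lithium exchange.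
- Comparison: this route is stronger on convergence and does not depend on a fragile electrophile. The chosen route gives a key-step product 11 in which every lactone carbon is present at, or one hydride step from, its final oxidation level, with C3 already fixed.

Key step: step 7

Assumption 1: (S,S)-Me-DuPhos is taken to give the (R) acid 5, by treating the carboxylate-bound half-ester as the carbon analogue of a chelating enamide; the configuration of 5 is to be confirmed before step 4, and the (R,R) ligand would be the direct replacement.
Assumption 2: compounds 1, 3 and 8 are taken to be purchasable.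

## Route

Step 1
Reactants: 1 5-hydroxyvanillin (3,4-dihydroxy-5-methoxybenzaldehyde)
Product: 2 3,4-bis(benzyloxy)-5-methoxybenzaldehyde
Conditions: BnBr (2.4 equiv), K2CO3 (3 equiv), DMF, 60 °C
Reagents that add atoms: benzyl bromide, BrCc1ccccc1
Why: Williamson ether synthesis on both phenoxides of the catechol; benzyl ethers are chosen because they should survive methoxide, hydride, the amine catalyst and mild acid and fall together under neutral hydrogenolysis at the end.

Step 2
Reactants: 2 3,4-bis(benzyloxy)-5-methoxybenzaldehyde; 3 dimethyl succinate
Product: 4 (E)-4-[3,4-bis(benzyloxy)-5-methoxyphenyl]-3-(methoxycarbonyl)but-3-enoic acid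
Conditions: NaOMe (1.5 equiv), MeOH, reflux; then aq. HCl
Reagents that add atoms: none
Why: Stobbe condensation: the succinate enolate adds to the aldehyde, the alkoxide closes onto the distal ester and base-induced ring opening by elimination gives the arylidene half-ester as its carboxylate, which makes the sequence irreversible. The two carboxyl carbons emerge differentiated (free acid for C5, methyl ester for C2), and the E isomer (aryl trans to the ester) should predominate.

Step 3
Reactants: 4 (E)-4-[3,4-bis(benzyloxy)-5-methoxyphenyl]-3-(methoxycarbonyl)but-3-enoic acid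
Product: 5 (R)-4-[3,4-bis(benzyloxy)-5-methoxyphenyl]-3-(methoxycarbonyl)butanoic acid
Conditions: H2 (5 atm), [Rh(cod)2]BF4 (1 mol %), (S,S)-Me-DuPhos (1.1 mol %), NaOMe (10 mol %), MeOH, rt
Reagents that add atoms: none
Why: Asymmetric hydrogenation of an itaconate-type half-ester: carboxylate and alkene bind the [Rh((S,S)-Me-DuPhos)]+ fragment as a five-membered chelate, so hydrogen is delivered to one alkene face and C3 is set as R under ligand control. This homogeneous catalyst should not cleave the benzyl ethers.

Step 4
Reactants: 5 (R)-4-[3,4-bis(benzyloxy)-5-methoxyphenyl]-3-(methoxycarbonyl)butanoic acid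
Product: 6 methyl (R)-2-[3,4-bis(benzyloxy)-5-methoxybenzyl]-4-(ethylsulfanyl)-4-oxobutanoate
Conditions: EtSH (1.5 equiv), EDC·HCl (1.3 equiv), DMAP (10 mol %), CH2Cl2, 0 °C to rt
Reagents that add atoms: ethanethiol, CCS
Why: Carbodiimide coupling with DMAP (Steglich thioesterification) converts only the free acid; the methyl ester is inert and C3, which is not alpha to the activated carboxyl, should keep its configuration.

Step 5
Reactants: 6 methyl (R)-2-[3,4-bis(benzyloxy)-5-methoxybenzyl]-4-(ethylsulfanyl)-4-oxobutanoate
Product: 7 methyl (R)-2-[3,4-bis(benzyloxy)-5-methoxybenzyl]-4-oxobutanoate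
Conditions: Et3SiH (3 equiv), 10% Pd/C (5 mol % Pd), acetone, rt
Reagents that add atoms: none
Why: Fukuyama reduction: the thioester C–S bond adds oxidatively to zerovalent palladium of Pd/C, Et3SiH exchanges thiolate for hydride and reductive elimination gives the aldehyde without further reduction. The methyl ester is inert, and an aprotic solvent without a hydrogen atmosphere is chosen to keep the benzyl ethers.

Step 6
Reactants: 8 vanillyl alcohol (4-(hydroxymethyl)-2-methoxyphenol)
Product: 9 2-methoxy-4-[(4-methylphenyl)sulfonylmethyl]phenol
Conditions: TolSO2Na (1.5 equiv), HCO2H/H2O (1:1), rt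
Reagents that add atoms: sodium p-toluenesulfinate, Cc1ccc(cc1)S(=O)[O-].[Na+]
Why: Acid ionises the para-hydroxybenzylic alcohol to a stabilised benzylic cation (the protonated quinone methide), which is captured at sulfur by the sulfinate in an SN1-type S-alkylation; the sulfone should be a crystalline, storable source of 10.

Step 7
Reactants: 7 methyl (R)-2-[3,4-bis(benzyloxy)-5-methoxybenzyl]-4-oxobutanoate; 9 2-methoxy-4-[(4-methylphenyl)sulfonylmethyl]phenol
Product: 11 methyl (2R,3R)-2-[3,4-bis(benzyloxy)-5-methoxybenzyl]-3-formyl-4-(4-hydroxy-3-methoxyphenyl)butanoate, via quinone methide 10 (not isolated)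
Conditions: 9 (1.5 equiv, in portions), (R)-α,α-diphenylprolinol trimethylsilyl ether (20 mol %), NaHCO3 (3 equiv, powdered), H2O (5 equiv), CHCl3, 0 °C to rt; filter, wash with pH 7 buffer, concentrate below 25 °C, no chromatography
Reagents that add atoms: none
Why: Bicarbonate deprotonates the phenol of 9 and the phenoxide expels p-toluenesulfinate in a 1,6-elimination, which releases quinone methide 10 slowly and reversibly so that its standing concentration stays low. Aldehyde 7 condenses with the secondary amine to the E enamine, whose carbon C4 adds to the exocyclic carbon C7 of 10 in a 1,6-conjugate addition; the return of aromaticity to ring A makes the addition irreversible, and hydrolysis of the iminium ion releases 11 and the catalyst. The closest known reaction type is the enamine-catalysed asymmetric 1,6-addition of aldehydes to isolated para-quinone methides, combined with the base-triggered release of quinone methides from hydroxybenzyl sulfones. No ring closes. The new stereocentre C4 is set by the catalyst: in the s-trans E enamine the diphenyl(silyloxy)methyl group of the (R) amine covers one face, and attack of 10 on the open face should give the R configuration at C4. The step needs C-alkylation at C4 in preference to N-alkylation of the catalyst, O-alkylation of phenoxides and self-aldol reaction, which the bulk of the amine, the low concentration of 10 and the reversible return of sulfinate to 10 should favour; only the exocyclic carbon of 10 is unhindered and electrophilic, so regioselectivity is not in question. C3 is not part of the enamine and bicarbonate should not enolise the ester, so C3 should stay R. The alpha-branched product should be too hindered to re-enter enamine formation with this catalyst, so C4 is expected to hold until step 8.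

Step 8
Reactants: 11 methyl (2R,3R)-2-[3,4-bis(benzyloxy)-5-methoxybenzyl]-3-formyl-4-(4-hydroxy-3-methoxyphenyl)butanoate
Product: 13 (3R,4R)-3-[3,4-bis(benzyloxy)-5-methoxybenzyl]-4-(4-hydroxy-3-methoxybenzyl)oxolan-2-one, via hydroxy ester 12 (not isolated)
Conditions: NaBH4 (1.5 equiv), MeOH/CH2Cl2, 0 °C; aq. NH4Cl; then p-TsOH·H2O (10 mol %), CH2Cl2, rt
Reagents that add atoms: none
Why: NaBH4 reduces the aldehyde chemoselectively beside the methyl ester and thereby removes the acidic C4–H at once; catalytic acid then closes the lactone by 5-exo-trig acyl substitution with loss of methanol. No base is used, so C3 and C4 should keep their configuration, and a cis lactone arising from the minor C4 epimer is to be separated here as a diastereomer.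

Step 9
Reactants: 13 (3R,4R)-3-[3,4-bis(benzyloxy)-5-methoxybenzyl]-4-(4-hydroxy-3-methoxybenzyl)oxolan-2-one
Product: 14 (-)-thujaplicatin, (3R,4R)-3-(3,4-dihydroxy-5-methoxybenzyl)-4-(4-hydroxy-3-methoxybenzyl)oxolan-2-one
Conditions: H2 (1 atm), 10% Pd/C, EtOAc/MeOH, rt; filtration and concentration under argon
Reagents that add atoms: none
Why: Heterogeneous hydrogenolysis of the two aryl benzyl ethers; the lactone, the aryl methyl ethers and the benzylic methylenes C7 and C7' (no leaving group) are inert, and the neutral medium should leave C3 untouched.

## Compound list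

1 | 5-hydroxyvanillin (3,4-dihydroxy-5-methoxybenzaldehyde) | COc1cc(C=O)cc(O)c1O | starting material
2 | 3,4-bis(benzyloxy)-5-methoxybenzaldehyde | COc1cc(C=O)cc(OCc2ccccc2)c1OCc1ccccc1 | intermediate
3 | dimethyl succinate | COC(=O)CCC(=O)OC | starting material
4 | (E)-4-[3,4-bis(benzyloxy)-5-methoxyphenyl]-3-(methoxycarbonyl)but-3-enoic acid | COC(=O)/C(CC(O)=O)=C/c1cc(OCc2ccccc2)c(OCc2ccccc2)c(OC)c1 | intermediate
5 | (R)-4-[3,4-bis(benzyloxy)-5-methoxyphenyl]-3-(methoxycarbonyl)butanoic acid | OC(=O)C[C@@H](Cc1cc(OCc2ccccc2)c(OCc2ccccc2)c(OC)c1)C(=O)OC | intermediate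
6 | methyl (R)-2-[3,4-bis(benzyloxy)-5-methoxybenzyl]-4-(ethylsulfanyl)-4-oxobutanoate | CCSC(=O)C[C@@H](Cc1cc(OCc2ccccc2)c(OCc2ccccc2)c(OC)c1)C(=O)OC | intermediate
7 | methyl (R)-2-[3,4-bis(benzyloxy)-5-methoxybenzyl]-4-oxobutanoate | O=CC[C@@H](Cc1cc(OCc2ccccc2)c(OCc2ccccc2)c(OC)c1)C(=O)OC | intermediate
8 | vanillyl alcohol (4-(hydroxymethyl)-2-methoxyphenol) | COc1cc(CO)ccc1O | starting material
9 | 2-methoxy-4-[(4-methylphenyl)sulfonylmethyl]phenol | COc1cc(CS(=O)(=O)c2ccc(C)cc2)ccc1O | intermediate
10 | 2-methoxy-4-methylidenecyclohexa-2,5-dien-1-one (quinone methide of ring A) | COC1=CC(=C)C=CC1=O | intermediate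
11 | methyl (2R,3R)-2-[3,4-bis(benzyloxy)-5-methoxybenzyl]-3-formyl-4-(4-hydroxy-3-methoxyphenyl)butanoate | COc1cc(C[C@@H](C=O)[C@@H](Cc2cc(OCc3ccccc3)c(OCc3ccccc3)c(OC)c2)C(=O)OC)ccc1O | intermediate
12 | methyl (2R,3R)-2-[3,4-bis(benzyloxy)-5-methoxybenzyl]-4-hydroxy-3-(4-hydroxy-3-methoxybenzyl)butanoate | COc1cc(C[C@@H](CO)[C@@H](Cc2cc(OCc3ccccc3)c(OCc3ccccc3)c(OC)c2)C(=O)OC)ccc1O | intermediate
13 | (3R,4R)-3-[3,4-bis(benzyloxy)-5-methoxybenzyl]-4-(4-hydroxy-3-methoxybenzyl)oxolan-2-one | COc1cc(C[C@H]2COC(=O)[C@@H]2Cc2cc(OCc3ccccc3)c(OCc3ccccc3)c(OC)c2)ccc1O | intermediate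
14 | (-)-thujaplicatin, (3R,4R)-3-(3,4-dihydroxy-5-methoxybenzyl)-4-(4-hydroxy-3-methoxybenzyl)oxolan-2-one | COc1cc(C[C@H]2COC(=O)[C@@H]2Cc2cc(O)c(O)c(OC)c2)ccc1O | target

## Step count and risk

Total: 9 steps. Longest linear sequence: 8 steps (steps 1 to 5 and 7 to 9, from 1 to 14); step 6 is a one-step branch from 8.

Least certain steps:

**Step 7 (key step).**
- What may go wrong: quinone methide 10 is transient and may be consumed before the enamine reaches it. The possible losses are N-alkylation of the amine catalyst (which stops turnover), O-alkylation of phenoxides with oligomerisation, and hydration.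
- Face selectivity may also erode if the C3 centre, allylic to the enamine, opposes the catalyst (a mismatched pair).
- Prolonged contact with base may epimerise C4 of 11.
- Fallback (sets out from 5, returns at 14): the same C4–C7 bond is made by auxiliary-controlled enolate alkylation (Evans alkylation). Acid 5 is activated as its mixed pivalic anhydride (pivaloyl chloride, Et3N) and acylates lithiated (R)-4-benzyl-1,3-oxazolidin-2-one, giving methyl (R)-2-[3,4-bis(benzyloxy)-5-methoxybenzyl]-4-[(R)-4-benzyl-2-oxo-1,3-oxazolidin-3-yl]-4-oxobutanoate F1. Commercial 4-(benzyloxy)-3-methoxybenzyl alcohol F2 is converted with PBr3 into 4-(benzyloxy)-3-methoxybenzyl bromide F3. The sodium Z enolate of F1 (NaHMDS, THF, -78 °C) should be alkylated by F3 on the face away from the auxiliary benzyl group, giving methyl (2R,3R)-2-[3,4-bis(benzyloxy)-5-methoxybenzyl]-3-[4-(benzyloxy)-3-methoxybenzyl]-4-[(R)-4-benzyl-2-oxo-1,3-oxazolidin-3-yl]-4-oxobutanoate F4. NaBH4 in THF/H2O removes the auxiliary reductively and leaves the methyl ester, giving methyl (2R,3R)-2-[3,4-bis(benzyloxy)-5-methoxybenzyl]-3-[4-(benzyloxy)-3-methoxybenzyl]-4-hydroxybutanoate F5. Catalytic p-TsOH closes this to (3R,4R)-3-[3,4-bis(benzyloxy)-5-methoxybenzyl]-4-[4-(benzyloxy)-3-methoxybenzyl]oxolan-2-one F6, and hydrogenolysis of all three benzyl ethers under the conditions of step 9 gives 14.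

**Step 3.**
- What may go wrong: face discrimination may be incomplete, or the sense of induction may be opposite to the one assumed, for this electron-rich trisubstituted arylidene half-ester; the reduction may also be slow.
- Fallback (sets out from 4, returns at 5): hydrogenation with an achiral catalyst ([Rh(cod)2]BF4 with 1,4-bis(diphenylphosphino)butane, H2, MeOH) gives racemic 4-[3,4-bis(benzyloxy)-5-methoxyphenyl]-3-(methoxycarbonyl)butanoic acid F7. This is resolved by crystallisation of the 1-phenylethylammonium salt of the (R) acid F8 (the amine enantiomer that makes this salt the less soluble one is chosen by trial). Acidification of F8 returns 5.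

**Step 5.**
- What may go wrong: the Et3SiH and Pd/C couple may cleave benzyl ethers or reduce the aldehyde further, or sulfur residues may stop the catalyst.
- Fallback (sets out from 5, returns at 7): BH3·SMe2 in THF at 0 °C reduces the free acid and leaves the methyl ester, giving methyl (R)-2-[3,4-bis(benzyloxy)-5-methoxybenzyl]-4-hydroxybutanoate F9. This is kept cold and neutral to avoid lactonisation and is oxidised with Dess–Martin periodinane to 7.

**Step 9.**
- What may go wrong: cleavage of the benzyl ether flanked by two oxygen substituents may be incomplete, or the catechol may oxidise during work-up.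
- Fallback (sets out from 13, returns at 14): Lewis-acid debenzylation with BCl3 and pentamethylbenzene as cation scavenger in CH2Cl2 at -78 °C, which cleaves benzyl ethers by ionisation and not by hydrogenolysis and makes no new compound on the way (F0).

## Further compounds

F1 | step 7 | methyl (R)-2-[3,4-bis(benzyloxy)-5-methoxybenzyl]-4-[(R)-4-benzyl-2-oxo-1,3-oxazolidin-3-yl]-4-oxobutanoate | O=C(C[C@@H](Cc1cc(OCc2ccccc2)c(OCc2ccccc2)c(OC)c1)C(=O)OC)N1[C@H](Cc2ccccc2)COC1=O
F2 | step 7 | 4-(benzyloxy)-3-methoxybenzyl alcohol | COc1cc(CO)ccc1OCc1ccccc1
F3 | step 7 | 4-(benzyloxy)-3-methoxybenzyl bromide | COc1cc(CBr)ccc1OCc1ccccc1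
F4 | step 7 | methyl (2R,3R)-2-[3,4-bis(benzyloxy)-5-methoxybenzyl]-3-[4-(benzyloxy)-3-methoxybenzyl]-4-[(R)-4-benzyl-2-oxo-1,3-oxazolidin-3-yl]-4-oxobutanoate | O=C([C@H](Cc1ccc(OCc2ccccc2)c(OC)c1)[C@@H](Cc1cc(OCc2ccccc2)c(OCc2ccccc2)c(OC)c1)C(=O)OC)N1[C@H](Cc2ccccc2)COC1=O
F5 | step 7 | methyl (2R,3R)-2-[3,4-bis(benzyloxy)-5-methoxybenzyl]-3-[4-(benzyloxy)-3-methoxybenzyl]-4-hydroxybutanoate | COc1cc(C[C@@H](CO)[C@@H](Cc2cc(OCc3ccccc3)c(OCc3ccccc3)c(OC)c2)C(=O)OC)ccc1OCc1ccccc1
F6 | step 7 | (3R,4R)-3-[3,4-bis(benzyloxy)-5-methoxybenzyl]-4-[4-(benzyloxy)-3-methoxybenzyl]oxolan-2-one | COc1cc(C[C@H]2COC(=O)[C@@H]2Cc2cc(OCc3ccccc3)c(OCc3ccccc3)c(OC)c2)ccc1OCc1ccccc1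
F7 | step 3 | racemic 4-[3,4-bis(benzyloxy)-5-methoxyphenyl]-3-(methoxycarbonyl)butanoic acid | OC(=O)CC(Cc1cc(OCc2ccccc2)c(OCc2ccccc2)c(OC)c1)C(=O)OC
F8 | step 3 | 1-phenylethylammonium (R)-4-[3,4-bis(benzyloxy)-5-methoxyphenyl]-3-(methoxycarbonyl)butanoate (hand of the amine not drawn) | CC([NH3+])c1ccccc1.[O-]C(=O)C[C@@H](Cc1cc(OCc2ccccc2)c(OCc2ccccc2)c(OC)c1)C(=O)OC
F9 | step 5 | methyl (R)-2-[3,4-bis(benzyloxy)-5-methoxybenzyl]-4-hydroxybutanoate | OCC[C@@H](Cc1cc(OCc2ccccc2)c(OCc2ccccc2)c(OC)c1)C(=O)OC
F0 | step 9 | none | none
A1 | alternative 1 | ethyl (R,E)-2-[3,4-bis(benzyloxy)-5-methoxybenzyl]-4-(4-benzyloxy-3-methoxyphenyl)-4-{[(bromomethyl)dimethylsilyl]oxy}but-2-enoate | CCOC(=O)/C(Cc1cc(OCc2ccccc2)c(OCc2ccccc2)c(OC)c1)=C/[C@H](c1ccc(OCc2ccccc2)c(OC)c1)O[Si](C)(C)CBr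
A2 | alternative 1 | ethyl 3-[3,4-bis(benzyloxy)-5-methoxyphenyl]-2-[(4S,5R)-5-(4-benzyloxy-3-methoxyphenyl)-2,2-dimethyl-1,2-oxasilolan-4-yl]propanoate, both epimers at the chain carbon | C[Si]1(C)C[C@@H](C(Cc2cc(OCc3ccccc3)c(OCc3ccccc3)c(OC)c2)C(=O)OCC)[C@H](c2ccc(OCc3ccccc3)c(OC)c2)O1
A3 | alternative 2 | 3-[3,4-bis(benzyloxy)-5-methoxybenzyl]-4-[4-(benzyloxy)-3-methoxybenzyl]furan-2(5H)-one | COc1cc(CC2=C(Cc3cc(OCc4ccccc4)c(OCc4ccccc4)c(OC)c3)C(=O)OC2)ccc1OCc1ccccc1
A4 | alternative 2 | tri-O-benzyl-(-)-thujaplicatin, (3R,4R)-3-[3,4-bis(benzyloxy)-5-methoxybenzyl]-4-[4-(benzyloxy)-3-methoxybenzyl]oxolan-2-one | COc1cc(C[C@H]2COC(=O)[C@@H]2Cc2cc(OCc3ccccc3)c(OCc3ccccc3)c(OC)c2)ccc1OCc1ccccc1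
A5 | alternative 3 | vinylboronic acid pinacol ester | C=CB1OC(C)(C)C(C)(C)O1
A6 | alternative 3 | 2-bromo-3-[3,4-bis(benzyloxy)-5-methoxyphenyl]prop-1-ene | C=C(Br)Cc1cc(OCc2ccccc2)c(OCc2ccccc2)c(OC)c1
A7 | alternative 3 | 4-(benzyloxy)-3-methoxyphenyl trifluoromethanesulfonate | COc1cc(OS(=O)(=O)C(F)(F)F)ccc1OCc1ccccc1
A8 | alternative 3 | (R)-2-{1-[4-(benzyloxy)-3-methoxyphenyl]-4-[3,4-bis(benzyloxy)-5-methoxyphenyl]-3-methylidenebutan-2-yl}-4,4,5,5-tetramethyl-1,3,2-dioxaborolane | COc1cc(C[C@@H](B2OC(C)(C)C(C)(C)O2)C(=C)Cc2cc(OCc3ccccc3)c(OCc3ccccc3)c(OC)c2)ccc1OCc1ccccc1
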